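The numbers in the tables come from a simulation for an exercise, noise included.

Wednesday's flask holds reagent to substrate in the ratio 1.20, and I treat that ratio as a budget through which I can follow one molecule.

| flask | substrate | reagent in the second phase | temperature | remark | time | volume of the second phase over the first |
|---|---|---|---|---|---|---|
| Wednesday's | 0.021 M | 1.2 equiv | 50 °C | the very flask that is asked about, followed so far |  |  |
| Friday's | 0.021 M | 1.8 equiv | 45 °C | run made earlier |  |  |
| flask | 0.021 M | 1.20 equiv | 50 °C |  | 8.0 d | 0.25 |

Wednesday's run (percent of the substrate charged)

| time / d | target / % | substrate / % |
|---|---|---|
| 0.833 | 33.2 | 1.4 |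
| 1.67 | 34.6 | 0.5 |
| 3.00 | 32.4 | 1.6 |
| 4.00 | 34.9 | 0 |
| 5.00 | 31.0 | 0 |
| 6.00 | 31.2 | 0.9 |

Friday's run (percent of the substrate charged)

| time / h | target / % | substrate / % |
|---|---|---|
| 8.00 | 27.0 | 0 |
| 15.0 | 11.5 | 0 |
| 20.0 | 7.9 | 0 |
| 30.0 | 3.2 | 0 |
| 40.0 | 5.1 | 0 |
| 48.0 | 3.6 | 0 |

(scatter of a reading: 1 percentage point)

- north-west: at 8.0 d take out 90% of the target then present, then wait 4.0 d
- south-west: at 8.0 d add substrate, 50.0% of the amount charged, then wait 4.0 d
- east: change nothing and wait 4.0 d more
- north: at 8.0 d raise the temperature by 20 K, then wait 4.0 d

- in the second phase: reagent in the second phase; everything else is in the first
- charges count per volume of the first phase; a concentration in a rate is the amount of a species over the volume of its own phase; every rate counts per litre of the first phase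
- target taken out counts as made
- the earlier runs hold the two phases in the same ratio of volumes as the flask asked about
- additions bring no volume worth counting

* target, in percent of the substrate first charged, at 8.0 d
* the option that brings most further target ("none" if no option brings more than 2 percentage points) (north-west / south-west / east / north / none)
* target present, with what was taken out counted in, in percent of the substrate first charged, after south-west
* target present, with what was taken out counted in, in percent of the substrate first charged, after east

I let a substrate molecule pay one reagent to become target. If the destruction seen on Friday's run takes reagent too, a destroyed target pays a second. If every reagent is used and substrate reads 0%, as at 4.00 d, this budget (a reagent balance) allows 80.0% target on Wednesday's flask. Its six readings average 32.9%. The allowed target minus the target read, 47.1%, I call the shortfall.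

So I suspect a fork that takes no reagent. Suppose it pairs one substrate with one target. Each pair then removes the two targets its molecules could have been and frees one reagent to destroy another, so a pair costs 3 targets, and on this supposition the pairs, each counted once, come to 15.7% of the substrate charged. My reckoning for target at 8.0 d is that average, 32.9%, and the same after east, but south-west brings the suspected partners together, so I expect it to lose target. The forecast gives 32%, best none, 32.5% after south-west and 31.5% after east, holding that “Added substrate finds no reagent”, and I part from it on south-west.

The flask gives 32.2%, best none, 32.2% after east and 1.20% after south-west.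

    reagent in the reaction phase ⇌ reagent in the second phase, rate k1*([reagent in the reaction phase] - [reagent in the second phase]/K1) per volume of the first phase (partition coefficient = 1.54, kL = 3.08 × 10⁻⁵ /s)
    reagent in the reaction phase + target → over-reacted product (k = 0.0756 /M/s, Ea = 68.0 kJ/mol)
    substrate + reagent in the reaction phase → target (k = 0.232 /M/s, Ea = 50.0 kJ/mol)
    reagent in the reaction phase + target → over-reaction product (k = 1.38 × 10⁻⁴ /M/s, Ea = 81.0 kJ/mol)
    substrate + target → side product (k = 0.00180 /M/s, Ea = 68.0 kJ/mol)
    (constants at 50 °C)

Target's half-life by the turning of substrate + target into side product alone, the other concentrations as charged, is 0.21 d, short against 8.0 d. The pairs are the side product, and each counts as two in a percentage, so the shortfall 47.1% gives 31.4% side product, where this flask holds 31.8%. The flask with 0.084 M substrate, at the same equivalents, ends with 8.85% target, so its shortfall of 71.2% gives 47.4% side product, and it holds 47.4%.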